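**Retrosynthetic overview**
- In each flavanone unit the ketone carbon C4 is bonded to C4a of a phloroglucinol-derived ring A, ortho to O1 and para to an alkoxy oxygen. Both C4–C4a bonds are therefore cut as intramolecular Friedel–Crafts acylations of a (3S,3'S)-bis(3-aryloxy-3-arylpropanoic acid), so both rings C close last and together.
- The two C2–O1 bonds and both stereocentres come from two successive iridium-catalysed asymmetric allylic etherifications of cinnamyl carbonates, first with 3,5-dimethoxyphenol, then with 3,5-bis(benzyloxy)phenol. Hydroboration and oxidation turn each vinyl group into CH2CO2H.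
- The two arms are told apart by an ester/nitrile pair: the rings B are joined first by SNAr of isovanillin on 4-fluorobenzonitrile, and one i-Bu2AlH reduction then gives the allylic alcohol of unit 1 and the aldehyde of unit 2.
- The 4'-oxygen is carried as a triisopropylsilyl ether and changed to the electron-poor acetate just before the ring closures. Methyl against benzyl on the two rings A encodes 7-OMe against 5'',7''-(OH)2; the chelated 5-OMe falls with BCl3.
- Ring order: rings B (diaryl ether), then rings A attached as aryl ethers, then both rings C.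

Key step: step 15

Remark: L is (Sa,Sc,Sc)-O,O'-(1,1'-binaphthalene-2,2'-diyl)-N,N-bis(1-phenylethyl)phosphoramidite, taken as the enantiomer that delivers the (S)-ethers; this sense of induction is to be confirmed on methyl cinnamyl carbonate, and the antipodal ligand is used if it proves opposite.

**Step 1**
Reactants: 1 isovanillin (3-hydroxy-4-methoxybenzaldehyde); 2 4-fluorobenzonitrile
Product: 3 4-(5-formyl-2-methoxyphenoxy)benzonitrile
Conditions: K2CO3, DMF, 100 °C
Reagents that add atoms: none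
Why: Nucleophilic aromatic substitution in which the phenoxide of 1 adds para to the nitrile and fluoride leaves from the Meisenheimer adduct; the methyl ether fixes which catechol oxygen is arylated.

**Step 2**
Reactants: 3 4-(5-formyl-2-methoxyphenoxy)benzonitrile
Product: 4 4-(5-formyl-2-hydroxyphenoxy)benzonitrile
Conditions: BBr3, CH2Cl2, −78 → 0 °C; H2O
Reagents that add atoms: none
Why: Lewis-acid ether cleavage in which bromide attacks the methyl group of the boron-complexed aryl methyl ether, while the diaryl ether has no carbon open to SN2 attack and the nitrile and aldehyde are recovered on hydrolysis.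

**Step 3**
Reactants: 4 4-(5-formyl-2-hydroxyphenoxy)benzonitrile
Product: 5 4-[5-formyl-2-(triisopropylsilyloxy)phenoxy]benzonitrile
Conditions: i-Pr3SiOTf, 2,6-lutidine, CH2Cl2, 0 °C
Reagents that add atoms: triisopropylsilyl triflate, CC(C)[Si](OS(=O)(=O)C(F)(F)F)(C(C)C)C(C)C
Why: O-silylation of the phenol with a silyl triflate and a hindered base, which installs a bulky ether expected to survive hydride, phenoxide and ylide reagents.

**Step 4**
Reactants: 5 4-[5-formyl-2-(triisopropylsilyloxy)phenoxy]benzonitrile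
Product: 6 methyl (E)-3-[3-(4-cyanophenoxy)-4-(triisopropylsilyloxy)phenyl]prop-2-enoate
Conditions: Ph3P=CHCO2Me, toluene, 80 °C
Reagents that add atoms: methyl (triphenylphosphoranylidene)acetate, COC(=O)C=P(c1ccccc1)(c1ccccc1)c1ccccc1
Why: Wittig olefination with a stabilised ylide, which should give the (E)-enoate under neutral conditions that leave the nitrile and the silyl ether alone.

**Step 5**
Reactants: 6 methyl (E)-3-[3-(4-cyanophenoxy)-4-(triisopropylsilyloxy)phenyl]prop-2-enoate
Product: 8 4-{5-[(E)-3-hydroxyprop-1-enyl]-2-(triisopropylsilyloxy)phenoxy}benzaldehyde, via aluminium aldiminate alkoxide 7 (not isolated)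
Conditions: i-Bu2AlH (4.5 equiv), CH2Cl2, −78 → 0 °C; aq. potassium sodium tartrate, then 10% aq. citric acid, 0 °C
Reagents that add atoms: water, O
Why: Hydride reduction in which the enoate undergoes 1,2-reduction to the allylic alcohol while the nitrile stops at the N-aluminio imine and is hydrolysed to the aldehyde, so one operation differentiates the two arms.

**Step 6**
Reactants: 8 4-{5-[(E)-3-hydroxyprop-1-enyl]-2-(triisopropylsilyloxy)phenoxy}benzaldehyde
Product: 9 methyl (E)-3-(4-{5-[(E)-3-hydroxyprop-1-enyl]-2-(triisopropylsilyloxy)phenoxy}phenyl)prop-2-enoate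
Conditions: Ph3P=CHCO2Me, toluene, 60 °C
Reagents that add atoms: methyl (triphenylphosphoranylidene)acetate, COC(=O)C=P(c1ccccc1)(c1ccccc1)c1ccccc1
Why: Wittig olefination with a stabilised ylide, which tolerates the free allylic alcohol and stores the second arm as an (E)-enoate that is inert in the first etherification.

**Step 7**
Reactants: 9 methyl (E)-3-(4-{5-[(E)-3-hydroxyprop-1-enyl]-2-(triisopropylsilyloxy)phenoxy}phenyl)prop-2-enoate
Product: 10 methyl (E)-3-(4-{5-[(E)-3-(methoxycarbonyloxy)prop-1-enyl]-2-(triisopropylsilyloxy)phenoxy}phenyl)prop-2-enoate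
Conditions: ClCO2Me, pyridine, CH2Cl2, 0 °C
Reagents that add atoms: methyl chloroformate, COC(=O)Cl
Why: O-acylation of the primary allylic alcohol to the linear methyl carbonate, the leaving group needed for iridium-catalysed allylic substitution.

**Step 8**
Reactants: 10 methyl (E)-3-(4-{5-[(E)-3-(methoxycarbonyloxy)prop-1-enyl]-2-(triisopropylsilyloxy)phenoxy}phenyl)prop-2-enoate; 11 3,5-dimethoxyphenol
Product: 12 methyl (E)-3-(4-{5-[(1S)-1-(3,5-dimethoxyphenoxy)prop-2-enyl]-2-(triisopropylsilyloxy)phenoxy}phenyl)prop-2-enoate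
Conditions: [Ir(cod)Cl]2 (2 mol %), L (4 mol %), catalyst pre-activated with n-PrNH2; 11 as its lithium aryloxide (n-BuLi, 2 equiv), THF, rt
Reagents that add atoms: none
Why: Iridium-catalysed asymmetric allylic etherification in which the cyclometalated iridium–phosphoramidite complex ionises the carbonate and the aryloxide attacks the aryl-substituted allyl terminus, the chiral ligand controlling the face of attack and so setting the (S)-centre; methyl ester and methyl carbonate are matched so that the methoxide set free cannot scramble the ester.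

**Step 9**
Reactants: 12 methyl (E)-3-(4-{5-[(1S)-1-(3,5-dimethoxyphenoxy)prop-2-enyl]-2-(triisopropylsilyloxy)phenoxy}phenyl)prop-2-enoate
Product: 13 (E)-3-(4-{5-[(1S)-1-(3,5-dimethoxyphenoxy)prop-2-enyl]-2-(triisopropylsilyloxy)phenoxy}phenyl)prop-2-en-1-ol
Conditions: i-Bu2AlH (2.5 equiv), CH2Cl2, −78 °C; aq. potassium sodium tartrate
Reagents that add atoms: none
Why: 1,2-Reduction of the enoate to the allylic alcohol by an aluminium hydride at low temperature, where the terminal alkene, the allyl aryl ether and the silyl ether should be untouched.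

**Step 10**
Reactants: 13 (E)-3-(4-{5-[(1S)-1-(3,5-dimethoxyphenoxy)prop-2-enyl]-2-(triisopropylsilyloxy)phenoxy}phenyl)prop-2-en-1-ol
Product: 14 (E)-3-(4-{5-[(1S)-1-(3,5-dimethoxyphenoxy)prop-2-enyl]-2-(triisopropylsilyloxy)phenoxy}phenyl)prop-2-enyl methyl carbonate
Conditions: ClCO2Me, pyridine, CH2Cl2, 0 °C
Reagents that add atoms: methyl chloroformate, COC(=O)Cl
Why: O-acylation of the allylic alcohol to the methyl carbonate under mildly basic conditions that do not disturb the first stereocentre.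

**Step 11**
Reactants: 14 (E)-3-(4-{5-[(1S)-1-(3,5-dimethoxyphenoxy)prop-2-enyl]-2-(triisopropylsilyloxy)phenoxy}phenyl)prop-2-enyl methyl carbonate; 15 3,5-bis(benzyloxy)phenol
Product: 16 2-{4-[(1S)-1-(3,5-bis(benzyloxy)phenoxy)prop-2-enyl]phenoxy}-4-[(1S)-1-(3,5-dimethoxyphenoxy)prop-2-enyl]-1-(triisopropylsilyloxy)benzene
Conditions: [Ir(cod)Cl]2 (2 mol %), L (4 mol %), catalyst pre-activated with n-PrNH2; 15 as its lithium aryloxide (n-BuLi, 2 equiv), THF, rt, stopped at full conversion
Reagents that add atoms: none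
Why: Second iridium-catalysed asymmetric allylic etherification, branched-selective as in step 8, in which the same ligand enantiomer sets the second (S)-centre under catalyst control because the first centre is remote from the reacting allyl unit.

**Step 12**
Reactants: 16 the bis(1-arylallyl aryl ether) of step 11
Product: 18 (3S)-3-{4-[5-((1S)-1-(3,5-dimethoxyphenoxy)-3-hydroxypropyl)-2-(triisopropylsilyloxy)phenoxy]phenyl}-3-[3,5-bis(benzyloxy)phenoxy]propan-1-ol, via bis(9-BBN) adduct 17 (not isolated)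
Conditions: 9-BBN (3 equiv), THF, 0 °C → rt; then 30% H2O2, 3 M aq. NaOAc, 0 °C → rt
Reagents that add atoms: hydrogen peroxide, OO
Why: Anti-Markovnikov hydroboration–oxidation in which the bulky borane places boron on the terminal carbon of each vinyl group, three atoms away from the ether oxygen, so that no β-alkoxy elimination is possible and the stereocentres are untouched.

**Step 13**
Reactants: 18 the (3S,3'S)-diol of step 12
Product: 20 (3S)-3-{4-[5-((1S)-2-carboxy-1-(3,5-dimethoxyphenoxy)ethyl)-2-(triisopropylsilyloxy)phenoxy]phenyl}-3-[3,5-bis(benzyloxy)phenoxy]propanoic acid, via dialdehyde 19 (not isolated)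
Conditions: TEMPO (0.3 equiv), PhI(OAc)2 (5 equiv), MeCN/H2O, 0 °C → rt
Reagents that add atoms: water, O
Why: Oxoammonium-mediated oxidation of both primary alcohols through the aldehyde hydrates to the carboxylic acids in a weakly acidic medium, which should disfavour E1cB loss of aryloxide from the β-aryloxy aldehydes.

**Step 14**
Reactants: 20 the 4'-O-triisopropylsilyl (3S,3'S)-diacid of step 13
Product: 22 (3S)-3-{4-[2-acetoxy-5-((1S)-2-carboxy-1-(3,5-dimethoxyphenoxy)ethyl)phenoxy]phenyl}-3-[3,5-bis(benzyloxy)phenoxy]propanoic acid, via free phenol diacid 21 (not isolated)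
Conditions: Bu4NF (3 equiv), AcOH (3 equiv), THF, 0 °C; then Ac2O, pyridine, 0 °C → rt; H2O, work-up at pH 3
Reagents that add atoms: acetic anhydride, CC(=O)OC(C)=O
Why: Buffered fluoride desilylation keeps the phenol protonated so that no para-quinone methide can expel the benzylic aryloxide, and acetylation in the same flask installs the electron-poor 4'-acetoxy group, the mixed anhydrides at the carboxyl groups being hydrolysed on aqueous work-up.

**Step 15**
Reactants: 22 the 4'-O-acetyl (3S,3'S)-diacid of step 14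
Product: 24 4'-O-acetyl-5-O-methyl-5'',7''-di-O-benzyl-7-O-methyltetrahydroochnaflavone, via bis(acyl trifluoroacetate) 23 (not isolated)
Conditions: (CF3CO)2O (3 equiv), CH2Cl2 (0.02 M), −20 → 0 °C; cold aq. NaHCO3
Reagents that add atoms: none
Why: (CF3CO)2O should convert both carboxyl groups into acyl trifluoroacetates, and the CF3CO2H set free activates each of them for attack by the ring carbon that lies ortho to the aryl ether oxygen and para to an alkoxy group, the Wheland intermediate then losing a proton. The closest known reaction type is the intramolecular Friedel–Crafts acylation of 3-aryloxypropanoic acids to chroman-4-ones. Each ring C closes in a 6-exo-trig mode at the acyl carbon, which forms the C4–C4a bond of unit 1 and of unit 2. No stereocentre is formed; the two C2 centres set in steps 8 and 11 are not part of the reacting system. Regioselectivity is not an issue because the two ortho positions of each 3,5-dialkoxyphenoxy ring are equivalent, and acylation has to outrun ionisation of the benzylic C2–O bonds, which the electron-poor 4'-acetoxy group, the low temperature, the high dilution and the absence of any base or strong Lewis acid are chosen to secure.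

**Step 16**
Reactants: 24 4'-O-acetyl-5-O-methyl-5'',7''-di-O-benzyl-7-O-methyltetrahydroochnaflavone
Product: 25 5-O-methyl-5'',7''-di-O-benzyl-7-O-methyltetrahydroochnaflavone
Conditions: HCl (1.25 M in MeOH, 0.5 equiv), MeOH/CH2Cl2, 0 °C → rt
Reagents that add atoms: none
Why: Acid-catalysed transesterification of the aryl acetate with methanol, chosen because base would open ring C of a 4'-hydroxyflavanone to the chalcone and racemise C2.

**Step 17**
Reactants: 25 5-O-methyl-5'',7''-di-O-benzyl-7-O-methyltetrahydroochnaflavone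
Product: 26 7-O-methyltetrahydroochnaflavone
Conditions: BCl3 (10 equiv), C6HMe5 (6 equiv), CH2Cl2, −78 → 0 °C; MeOH, then H2O
Reagents that add atoms: none
Why: Lewis-acid ether cleavage in which BCl3 removes both benzyl groups with pentamethylbenzene as cation scavenger and, through chelation to the C4 carbonyl, only the peri 5-O-methyl group, while the unchelated 7-O-methyl group should stay.

**Compound list**
1 | isovanillin (3-hydroxy-4-methoxybenzaldehyde) | COc1ccc(C=O)cc1O | starting material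
2 | 4-fluorobenzonitrile | N#Cc1ccc(F)cc1 | starting material
3 | 4-(5-formyl-2-methoxyphenoxy)benzonitrile | COc1ccc(C=O)cc1Oc1ccc(C#N)cc1 | intermediate
4 | 4-(5-formyl-2-hydroxyphenoxy)benzonitrile | O=Cc1ccc(O)c(Oc2ccc(C#N)cc2)c1 | intermediate
5 | 4-[5-formyl-2-(triisopropylsilyloxy)phenoxy]benzonitrile | CC(C)[Si](Oc1ccc(C=O)cc1Oc1ccc(C#N)cc1)(C(C)C)C(C)C | intermediate
6 | methyl (E)-3-[3-(4-cyanophenoxy)-4-(triisopropylsilyloxy)phenyl]prop-2-enoate | COC(=O)/C=C/c1ccc(O[Si](C(C)C)(C(C)C)C(C)C)c(Oc2ccc(C#N)cc2)c1 | intermediate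
7 | O-diisobutylaluminium alkoxide and N-diisobutylaluminium aldimine formed from 6 | CC(C)C[Al](CC(C)C)OC/C=C/c1ccc(O[Si](C(C)C)(C(C)C)C(C)C)c(Oc2ccc(C=N[Al](CC(C)C)CC(C)C)cc2)c1 | intermediate
8 | 4-{5-[(E)-3-hydroxyprop-1-enyl]-2-(triisopropylsilyloxy)phenoxy}benzaldehyde | OC/C=C/c1ccc(O[Si](C(C)C)(C(C)C)C(C)C)c(Oc2ccc(C=O)cc2)c1 | intermediate
9 | methyl (E)-3-(4-{5-[(E)-3-hydroxyprop-1-enyl]-2-(triisopropylsilyloxy)phenoxy}phenyl)prop-2-enoate | OC/C=C/c1ccc(O[Si](C(C)C)(C(C)C)C(C)C)c(Oc2ccc(/C=C/C(=O)OC)cc2)c1 | intermediate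
10 | methyl (E)-3-(4-{5-[(E)-3-(methoxycarbonyloxy)prop-1-enyl]-2-(triisopropylsilyloxy)phenoxy}phenyl)prop-2-enoate | COC(=O)OC/C=C/c1ccc(O[Si](C(C)C)(C(C)C)C(C)C)c(Oc2ccc(/C=C/C(=O)OC)cc2)c1 | intermediate
11 | 3,5-dimethoxyphenol | COc1cc(O)cc(OC)c1 | starting material
12 | methyl (E)-3-(4-{5-[(1S)-1-(3,5-dimethoxyphenoxy)prop-2-enyl]-2-(triisopropylsilyloxy)phenoxy}phenyl)prop-2-enoate | C=C[C@H](Oc1cc(OC)cc(OC)c1)c1ccc(O[Si](C(C)C)(C(C)C)C(C)C)c(Oc2ccc(/C=C/C(=O)OC)cc2)c1 | intermediate
13 | (E)-3-(4-{5-[(1S)-1-(3,5-dimethoxyphenoxy)prop-2-enyl]-2-(triisopropylsilyloxy)phenoxy}phenyl)prop-2-en-1-ol | C=C[C@H](Oc1cc(OC)cc(OC)c1)c1ccc(O[Si](C(C)C)(C(C)C)C(C)C)c(Oc2ccc(/C=C/CO)cc2)c1 | intermediate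
14 | methyl carbonate of 13 | C=C[C@H](Oc1cc(OC)cc(OC)c1)c1ccc(O[Si](C(C)C)(C(C)C)C(C)C)c(Oc2ccc(/C=C/COC(=O)OC)cc2)c1 | intermediate
15 | 3,5-bis(benzyloxy)phenol | Oc1cc(OCc2ccccc2)cc(OCc2ccccc2)c1 | starting material
16 | 2-{4-[(1S)-1-(3,5-bis(benzyloxy)phenoxy)prop-2-enyl]phenoxy}-4-[(1S)-1-(3,5-dimethoxyphenoxy)prop-2-enyl]-1-(triisopropylsilyloxy)benzene | C=C[C@H](Oc1cc(OC)cc(OC)c1)c1ccc(O[Si](C(C)C)(C(C)C)C(C)C)c(Oc2ccc(cc2)[C@@H](Oc2cc(OCc3ccccc3)cc(OCc3ccccc3)c2)C=C)c1 | intermediate
17 | bis(B-alkyl-9-borabicyclo[3.3.1]nonane) adduct of 16, boron on both terminal carbons | C(CB1C2CCCC1CCC2)[C@H](Oc1cc(OC)cc(OC)c1)c1ccc(O[Si](C(C)C)(C(C)C)C(C)C)c(Oc2ccc(cc2)[C@@H](Oc2cc(OCc3ccccc3)cc(OCc3ccccc3)c2)CCB2C3CCCC2CCC3)c1 | intermediate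
18 | (3S,3'S)-diol: both vinyl groups of 16 converted to CH2CH2OH | OCC[C@H](Oc1cc(OC)cc(OC)c1)c1ccc(O[Si](C(C)C)(C(C)C)C(C)C)c(Oc2ccc(cc2)[C@@H](Oc2cc(OCc3ccccc3)cc(OCc3ccccc3)c2)CCO)c1 | intermediate
19 | (3S,3'S)-dialdehyde corresponding to 18 | O=CC[C@H](Oc1cc(OC)cc(OC)c1)c1ccc(O[Si](C(C)C)(C(C)C)C(C)C)c(Oc2ccc(cc2)[C@@H](Oc2cc(OCc3ccccc3)cc(OCc3ccccc3)c2)CC=O)c1 | intermediate
20 | (3S,3'S)-bis(3-aryloxypropanoic acid), 4'-O-triisopropylsilyl | OC(=O)C[C@H](Oc1cc(OC)cc(OC)c1)c1ccc(O[Si](C(C)C)(C(C)C)C(C)C)c(Oc2ccc(cc2)[C@@H](Oc2cc(OCc3ccccc3)cc(OCc3ccccc3)c2)CC(=O)O)c1 | intermediate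
21 | (3S,3'S)-bis(3-aryloxypropanoic acid), free 4'-OH | OC(=O)C[C@H](Oc1cc(OC)cc(OC)c1)c1ccc(O)c(Oc2ccc(cc2)[C@@H](Oc2cc(OCc3ccccc3)cc(OCc3ccccc3)c2)CC(=O)O)c1 | intermediate
22 | (3S,3'S)-bis(3-aryloxypropanoic acid), 4'-O-acetyl, with 3,5-dimethoxyphenoxy and 3,5-bis(benzyloxy)phenoxy groups | OC(=O)C[C@H](Oc1cc(OC)cc(OC)c1)c1ccc(OC(C)=O)c(Oc2ccc(cc2)[C@@H](Oc2cc(OCc3ccccc3)cc(OCc3ccccc3)c2)CC(=O)O)c1 | intermediate
23 | bis(acyl trifluoroacetate) of 22 | O=C(C[C@H](Oc1cc(OC)cc(OC)c1)c1ccc(OC(C)=O)c(Oc2ccc(cc2)[C@@H](Oc2cc(OCc3ccccc3)cc(OCc3ccccc3)c2)CC(=O)OC(=O)C(F)(F)F)c1)OC(=O)C(F)(F)F | intermediate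
24 | 4'-O-acetyl-5-O-methyl-5'',7''-di-O-benzyl-7-O-methyltetrahydroochnaflavone, (2S,2''S) | COc1cc(OC)c2c(c1)O[C@H](c1ccc(OC(C)=O)c(Oc3ccc([C@@H]4CC(=O)c5c(OCc6ccccc6)cc(OCc6ccccc6)cc5O4)cc3)c1)CC2=O | intermediate
25 | 5-O-methyl-5'',7''-di-O-benzyl-7-O-methyltetrahydroochnaflavone, (2S,2''S) | COc1cc(OC)c2c(c1)O[C@H](c1ccc(O)c(Oc3ccc([C@@H]4CC(=O)c5c(OCc6ccccc6)cc(OCc6ccccc6)cc5O4)cc3)c1)CC2=O | intermediate
26 | 7-O-methyltetrahydroochnaflavone, (2S,2''S) | COc1cc(O)c2c(c1)O[C@H](c1ccc(O)c(Oc3ccc([C@@H]4CC(=O)c5c(O)cc(O)cc5O4)cc3)c1)CC2=O | target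

**Step count and risks**
Total step count: 17. Longest linear sequence: 17 steps, from 1.

Steps most likely to fail:

1. Step 15. The CF3CO2H formed may ionise the benzylic C2–O bonds, with loss of the phenol and racemisation. The activated acyl groups may also lose aryloxide by E1cB elimination, and ring A may be trifluoroacetylated. The fallback sets out from 20 and comes back at 24, and it replaces the anhydride by an amide-derived electrophile in a pyridine-buffered medium. Coupling of 20 with Me2NH·HCl (EDC·HCl, HOBt, i-Pr2NEt, CH2Cl2) should give the 4'-O-triisopropylsilyl bis(N,N-dimethylamide) F1. The silyl ether is then exchanged for the acetate as in step 14, giving the 4'-O-acetyl bis(N,N-dimethylamide) F2. Tf2O with 2-chloropyridine (CH2Cl2, −78 → 0 °C) should convert each amide into an O-triflyl iminium ion that ring A attacks in an intramolecular Vilsmeier–Haack-type acylation, giving the bis(iminium) triflate F3. Hydrolysis with aq. NaHCO3 gives 24.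

2. Step 11 (the same concern applies to step 8). The iridium catalyst may re-ionise the allyl aryl ether already present, which would epimerise the first centre, exchange the aryloxide or isomerise the ether to the linear one. Facial control at the new centre may also be incomplete. The fallback sets out from 13 and comes back at 16. Sharpless asymmetric epoxidation (Ti(OiPr)4, L-(+)-diethyl tartrate, t-BuOOH, 4 Å sieves, CH2Cl2, −20 °C) should give the (2S,3S)-epoxy alcohol F4. Opening at the benzylic C3 with inversion by 15 (Ti(OiPr)4, CH2Cl2, rt) should give the (2S,3R)-3-aryloxy-1,2-diol F5. Thiocarbonyldiimidazole converts the diol into the cyclic thionocarbonate F6, and Corey–Winter elimination with 1,3-dimethyl-2-phenyl-1,3,2-diazaphospholidine (THF, 40 °C) gives the terminal alkene 16 with the (S)-centre in place.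

3. Step 17. Demethylation at O5 may be incomplete, or the Lewis acid may open ring C to the chalcone and so erode the C2 configuration. The fallback sets out from 25 and comes back at 26, and it separates the two events. Hydrogenolysis (H2, Pd/C, EtOAc) removes both benzyl groups under neutral conditions and should give 5-O-methyl-7-O-methyltetrahydroochnaflavone F7. Chelation-controlled demethylation of the peri methoxy group with anhydrous AlCl3 in MeCN at rt then gives 26.

**Further compounds**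
F1 | step 15 | 4'-O-triisopropylsilyl (3S,3'S)-bis(N,N-dimethyl-3-aryloxypropanamide) | CN(C)C(=O)C[C@H](Oc1cc(OC)cc(OC)c1)c1ccc(O[Si](C(C)C)(C(C)C)C(C)C)c(Oc2ccc(cc2)[C@@H](Oc2cc(OCc3ccccc3)cc(OCc3ccccc3)c2)CC(=O)N(C)C)c1
F2 | step 15 | 4'-O-acetyl (3S,3'S)-bis(N,N-dimethyl-3-aryloxypropanamide) | CN(C)C(=O)C[C@H](Oc1cc(OC)cc(OC)c1)c1ccc(OC(C)=O)c(Oc2ccc(cc2)[C@@H](Oc2cc(OCc3ccccc3)cc(OCc3ccccc3)c2)CC(=O)N(C)C)c1
F3 | step 15 | bis(C4 N,N-dimethyliminium) triflate of 24 | COc1cc(OC)c2c(c1)O[C@H](c1ccc(OC(C)=O)c(Oc3ccc([C@@H]4CC(=[N+](C)C)c5c(OCc6ccccc6)cc(OCc6ccccc6)cc5O4)cc3)c1)CC2=[N+](C)C.[O-]S(=O)(=O)C(F)(F)F.[O-]S(=O)(=O)C(F)(F)F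
F4 | step 11 | (2S,3S)-2,3-epoxy alcohol from 13 | C=C[C@H](Oc1cc(OC)cc(OC)c1)c1ccc(O[Si](C(C)C)(C(C)C)C(C)C)c(Oc2ccc(cc2)[C@@H]2O[C@H]2CO)c1
F5 | step 11 | (2S,3R)-3-[3,5-bis(benzyloxy)phenoxy]-3-arylpropane-1,2-diol | C=C[C@H](Oc1cc(OC)cc(OC)c1)c1ccc(O[Si](C(C)C)(C(C)C)C(C)C)c(Oc2ccc(cc2)[C@@H](Oc2cc(OCc3ccccc3)cc(OCc3ccccc3)c2)[C@@H](O)CO)c1
F6 | step 11 | cyclic thionocarbonate of F5 | C=C[C@H](Oc1cc(OC)cc(OC)c1)c1ccc(O[Si](C(C)C)(C(C)C)C(C)C)c(Oc2ccc(cc2)[C@@H](Oc2cc(OCc3ccccc3)cc(OCc3ccccc3)c2)[C@@H]2COC(=S)O2)c1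
F7 | step 17 | 5-O-methyl-7-O-methyltetrahydroochnaflavone, (2S,2''S) | COc1cc(OC)c2c(c1)O[C@H](c1ccc(O)c(Oc3ccc([C@@H]4CC(=O)c5c(O)cc(O)cc5O4)cc3)c1)CC2=O
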